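I follow the charge.

    target → over-reaction product (k1 = 0.00867 h⁻¹)
    starting material → target, rate k2*[starting material]/(1 + ([starting material]/sat2)) (sat2 = 15.4 mM, k2 = 0.214 h⁻¹)
    target ⇌ isomer of the product (K3 = 0.22, k3 = 0.112 h⁻¹)
    solid substrate ⇌ starting material, rate k4*(cs4 - [starting material]) while solid is left; crystals form when [starting material] > cs4 (cs4 = 17 mM, k4 = 0.238 h⁻¹)

solid substrate 24 mM; time 30 h

- elm: doubling the solubility in step 4, all else as stated
- birch: doubling the dissolution coefficient of step 4, all else as stated

- solid, in amounts per volume of the solution: solid substrate
- at the start none of the solid substrate is in solution
- run time (flask): 30 h

- how much target there is at 30 h, in percent of the solid substrate charged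
- the change that raises the amount of target at 30 h, in percent of the solid substrate charged most ("none" if none brings more than 2 percentage points) (elm / birch / none)
- amount of target at 30 h, in percent of the solid substrate charged, after birch

**The drain.** The solid substrate is the one charge, so it is the limiting reagent, and I book its moles. The isomerisation relaxes with a half-life of 1.12 h, short against the 30 h run, so I treat target and isomer of the product as one pool, with target holding 82.0 % of it at equilibrium. Over-reaction acts on target, so the pool loses moles at the drain constant 0.00711 h⁻¹, the over-reaction constant times that share. Drain turnovers are this constant times the hours spent in the pool.

**Entry time.** Dissolution could deliver 506 % of the charge by the end into a solution kept empty, if the solid never ran out. A mole waits, on my estimate, for half the supply time, 2.97 h, plus a conversion time of 9.83 h, taken cautiously with c(starting material) at the solubility. Since that conversion time is shorter than the run, I book the charge into the pool, on average at 12.8 h.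

**Closing books.** That gives 0.122 turnovers. So I book 11.5 % to over-reaction product, 15.9 % to isomer of the product, and 72.5 % to target. Birch halves the supply wait, which leaves 71.8 %. In my books, faster supply adds pool hours and no moles, so I choose none.

**The forecast.** It gives 70.4 %, 69.9 % after birch and none, saying “Elm is similar, so neither helps.” Its target is lower than mine.

**The flask.** The simulation gives 70.4 %, 70.1 % after birch and best none, with elm moving target by −0.52 percentage points and birch by −0.35 points. In this flask the drain time 141 h is longer than the 30 h run, and the over-reaction product reads 12.3 %, which is 0.131 turnovers against my 0.122. The neighbour flask read at 2.0 d holds 63.1 % of target, and the drain from there to the neighbour flask left until 5.0 d is 0.512 turnovers, which leaves 37.8 %; that flask reads 37.9 %.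

The numbers of this flask are assumed; what happens was integrated by code.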